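**Strategy.** Galbulin is a constitutional isomer of the all-trans head-to-head [2+2] dimer of (E)-methylisoeugenol, and the route rests on that. The saturated ring C1–C2–C3–C4–C4a–C8a is disconnected at C1–C8a, and a C1–C4 bond is added to give a cyclobutane. In the key step, one-electron oxidation cleaves this bis-benzylic cyclobutane bond. The benzylic cation at C1 then closes onto the ortho carbon (C8a) of the veratryl ring on C4, and hydrogen-atom return gives the tetralin. This four-to-six ring expansion keeps the trans C2/C3 methyl centres and sets C1. The precursor is (1R,2R,3S,4S)-1,2-bis(3,4-dimethoxyphenyl)-3,4-dimethylcyclobutane, made by one enantioselective radical-cation dimerisation.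

Key step: step 2

Remark on the chemistry: methylisoeugenol is assumed to be used as its commercial E isomer. The chiral ion-pair photocatalyst is taken as an available catalyst and its preparation is not counted. Step 1 is a dimerisation and step 2 an isomerisation, so neither forms a coproduct.

**Step 1**
Reactants: 1 (E)-methylisoeugenol [(E)-1,2-dimethoxy-4-(prop-1-en-1-yl)benzene], two molecules
Product: 2 (1R,2R,3S,4S)-1,2-bis(3,4-dimethoxyphenyl)-3,4-dimethylcyclobutane (all-trans, C2-symmetric)
Conditions: thioxanthylium photoredox cation paired with a confined chiral imidodiphosphorimidate (IDPi) anion (2 mol%, enantiomer chosen for the 1R,2R,3S,4S product), CH2Cl2, green LEDs, −78 °C or lower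
Reagents that add atoms: none
Why: Enantioselective radical-cation [2+2] homodimerisation of an electron-rich β-methylstyrene should give the head-to-head trans,anti,trans cyclobutane, with the chiral counteranion paired to the alkene radical cation selecting the face and so setting all four stereocentres, and with the product radical cation reduced by monomer (chain electron transfer) before it can revert.

**Step 2**
Reactants: 2 (1R,2R,3S,4S)-1,2-bis(3,4-dimethoxyphenyl)-3,4-dimethylcyclobutane
Product: 3 (1S,2S,3R)-galbulin [(1S,2S,3R)-1-(3,4-dimethoxyphenyl)-6,7-dimethoxy-2,3-dimethyl-1,2,3,4-tetrahydronaphthalene]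
Conditions: 9-mesityl-10-methylacridinium tetrafluoroborate (5 mol%), (PhS)2 (10 mol%), DCE/HFIP 9:1, 0.01 M, 450 nm LEDs, rt, Ar
Reagents that add atoms: none
Why: Photoexcited acridinium oxidises a veratryl ring of 2 and the radical cation cleaves the strained bis-benzylic C1–C2 cyclobutane bond to a distonic 1,4-radical cation, whose benzylic cation end attacks the other veratryl ring at C6' (para to its 3-OMe); after loss of the arenium proton the benzylic radical at tetralin C4 takes H• from PhSH while PhS• re-oxidises the acridine radical, so the step is a net redox-neutral isomerisation. The closest known reaction type is the radical-cation (photoinduced electron transfer or DDQ) 1,3-shift of 1,2-diarylcyclobutanes to 1-aryltetralins and 1-aryl-dihydronaphthalenes, the aryl analogue of the cation-radical vinylcyclobutane rearrangement. The one ring formed closes by a six-membered Friedel–Crafts (6-endo-type) attack of the arene on the benzylic cation, so the four cyclobutane carbons are joined by the two arene carbons C4a and C8a. C2 and C3 are not touched and keep the trans methyl configuration of 2, while C1 is set in the ring closure through a chair-like transition state with the aryl group pseudo-equatorial and trans to the C2 methyl, which is also the thermodynamic all-equatorial arrangement, so the configuration of the aryl-bearing carbons of 2 does not matter. The step needs cleavage of the bis-benzylic bond only (the weakest bond, giving two stabilised benzylic centres), closure para rather than ortho to OMe (sterics and para activation), and 1,6-closure faster than retro-[2+2] fragmentation, whose alkene products are kept from re-dimerising by the high dilution.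

**Compound list**
1 | (E)-methylisoeugenol, (E)-1,2-dimethoxy-4-(prop-1-en-1-yl)benzene | COc1ccc(/C=C/C)cc1OC | starting material
2 | (1R,2R,3S,4S)-1,2-bis(3,4-dimethoxyphenyl)-3,4-dimethylcyclobutane | COc1ccc([C@@H]2[C@@H](C)[C@H](C)[C@H]2c2ccc(OC)c(OC)c2)cc1OC | intermediate
3 | (1S,2S,3R)-galbulin | COc1ccc([C@H]2c3cc(OC)c(OC)cc3C[C@@H](C)[C@@H]2C)cc1OC | target

**Total step count:** 2
**Longest linear sequence:** 2

**Steps most likely to fail** (the route has only two steps, so both are ranked):

1. Step 2. The ring-opened radical cation may fragment further (retro-[2+2]) instead of closing. This would lower conversion and, if the liberated alkene re-dimerises, erode enantiopurity; the electron-rich product may also be over-oxidised. Fallback, setting out from 2: DDQ (1.2 equiv, CH2Cl2, 0 °C to rt) should effect the known oxidative ring opening/Friedel–Crafts ring expansion of this class of cyclobutane lignan to the 1,2-dihydronaphthalene (1S,2R)-cyclogalgravin F1. The oxidant then traps the cyclised intermediate irreversibly by a second oxidation rather than by hydrogen-atom return. Hydrogenation of F1 (H2, Pd/C, EtOAc, rt) should add hydrogen to C3=C4 on the face away from the pseudo-axial C1 aryl group, leaving the C3 methyl trans to the C2 methyl. This comes back to the route at 3.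

2. Step 1. Facial control by the chiral counteranion may be insufficient with the more electron-rich dimethoxy substrate, and the product may re-oxidise and revert in the flask. Fallback, setting out from 1: racemic radical-cation dimerisation with an achiral oxidant (PhI(OCOCF3)2 cat., HFIP, rt, or [Ru(bpz)3](PF6)2, visible light, air, MeNO2) should give the all-trans cyclobutane as a racemate, that is 2 together with its enantiomer, (1S,2S,3R,4R)-1,2-bis(3,4-dimethoxyphenyl)-3,4-dimethylcyclobutane F2. Preparative chiral SFC separates the two, F2 is discarded, and the route resumes at 2.

**Further compounds**
F1 | step 2 | (1S,2R)-cyclogalgravin, (1S,2R)-1-(3,4-dimethoxyphenyl)-6,7-dimethoxy-2,3-dimethyl-1,2-dihydronaphthalene | COc1ccc([C@H]2c3cc(OC)c(OC)cc3C=C(C)[C@@H]2C)cc1OC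
F2 | step 1 | (1S,2S,3R,4R)-1,2-bis(3,4-dimethoxyphenyl)-3,4-dimethylcyclobutane | COc1ccc([C@H]2[C@H](C)[C@@H](C)[C@@H]2c2ccc(OC)c(OC)c2)cc1OC
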